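## Retrosynthetic overview

1. Structural feature: in the only ring of the target, C1(=O), C2(OMe), C3(H) and C4(=O) are the four carbons of a 2-methoxycyclobutenone. C5 and C6 are the two carbons of an alkyne whose outer carbon (C6) already bears the whole all-E chain C1'–C24' with its six methyl groups. Cutting C1–C6 (Moore rearrangement) leads back to carbinol 22.
2. 22 comes from dimethyl squarate 16 and the lithium acetylide of skipped enyne 15. Silylation, 1,2-reduction and acid-induced allylic transposition then replace one methoxy group by hydrogen and leave the carbinol carbon next to the ring CH.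
3. 15 comes from all-E-hexaprenyl bromide 11 and trimethylsilylacetylene 12 (bond C1'–C6).
4. The C30 chain is cut at C12'–C13' into two farnesol-derived halves, allyl sulfone 3 and ω-bromide 6.
5. Ring order: the four-membered ring is bought with 16, and the six-membered quinone ring is closed in the last step.

Key step: step 16

Assumption: the cyclobutene intermediates 18–22 are handled as racemates (20 as a mixture of diastereomers); the target is achiral, so this has no consequence.

"Hexaprenylethynyl" means –C≡C–CH2–CH=C(CH3)–…, an ethynyl group whose outer carbon carries the all-E-hexaprenyl chain.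

## Route

Step 1
Reactants: 1 (2E,6E)-farnesol
Product: 2 (2E,6E)-farnesyl bromide
Conditions: PBr3 (0.4 equiv), Et2O, 0 °C; used crude
Reagents that add atoms: phosphorus tribromide, BrP(Br)Br
Why: Bromination of the primary allylic alcohol through its phosphite ester is an SN2 displacement that at low temperature should leave the position and E geometry of the C2–C3 alkene unchanged.

Step 2
Reactants: 2 (2E,6E)-farnesyl bromide
Product: 3 (2E,6E)-farnesyl p-tolyl sulfone
Conditions: p-TolSO2Na, DMF, rt
Reagents that add atoms: sodium p-toluenesulfinate, Cc1ccc(cc1)S(=O)[O-].[Na+]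
Why: The soft sulfur end of the ambident sulfinate displaces the primary allylic bromide (SN2 S-alkylation), which should give the sulfone and not the sulfinate ester.

Step 3
Reactants: 1 (2E,6E)-farnesol
Product: 4 (2E,6E)-farnesyl tert-butyldiphenylsilyl ether
Conditions: TBDPSCl, imidazole, CH2Cl2, rt
Reagents that add atoms: tert-butyldiphenylsilyl chloride, CC(C)(C)[Si](Cl)(c1ccccc1)c1ccccc1
Why: This is a standard silylation of a primary alcohol, and the bulky silyl ether tolerates SeO2, sulfonyl carbanions and hydride and, unlike an allylic ester, is not ionised by zerovalent palladium in step 7.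

Step 4
Reactants: 4 (2E,6E)-farnesyl tert-butyldiphenylsilyl ether
Product: 5 (2E,6E,10E)-12-(tert-butyldiphenylsilyloxy)-2,6,10-trimethyldodeca-2,6,10-trien-1-ol
Conditions: SeO2 (cat.), t-BuOOH, salicylic acid (cat.), CH2Cl2, 0 °C; stopped at partial conversion, 4 recycled
Reagents that add atoms: tert-butyl hydroperoxide, CC(C)(C)OO (its oxygen is passed on by SeO2, O=[Se]=O)
Why: In the Riley allylic oxidation an ene reaction and a [2,3]-sigmatropic shift take place preferentially at the most accessible terminal trisubstituted alkene and hydroxylate the methyl group trans to the chain, which sets the 10E (later 10'E) geometry.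

Step 5
Reactants: 5 (2E,6E,10E)-12-(tert-butyldiphenylsilyloxy)-2,6,10-trimethyldodeca-2,6,10-trien-1-ol
Product: 6 (2E,6E,10E)-12-bromo-3,7,11-trimethyldodeca-2,6,10-trienyl tert-butyldiphenylsilyl ether
Conditions: CBr4, PPh3, CH2Cl2, 0 °C
Reagents that add atoms: carbon tetrabromide, BrC(Br)(Br)Br
Why: The Appel reaction turns the primary allylic alcohol into the bromide by SN2 displacement of the oxyphosphonium group under nearly neutral conditions that spare the silyl ether and the alkene geometry.

Step 6
Reactants: 3 (2E,6E)-farnesyl p-tolyl sulfone; 6 (2E,6E,10E)-12-bromo-3,7,11-trimethyldodeca-2,6,10-trienyl tert-butyldiphenylsilyl ether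
Product: 8 (±)-13-(p-tolylsulfonyl)-all-E-hexaprenyl tert-butyldiphenylsilyl ether, via lithiated sulfone 7 (not isolated)
Conditions: 3, n-BuLi, THF/DMPU, −78 °C; then 6, −78 → −20 °C
Reagents that add atoms: none
Why: The sulfonyl-stabilised allyl anion is alkylated at its α-carbon by the primary allylic bromide (Julia-type allyl sulfone alkylation), which forms C12'–C13' and a racemic sulfone-bearing centre that step 7 erases.

Step 7
Reactants: 8 (±)-13-(p-tolylsulfonyl)-all-E-hexaprenyl tert-butyldiphenylsilyl ether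
Product: 9 all-E-hexaprenyl tert-butyldiphenylsilyl ether
Conditions: PdCl2(dppp) (5 mol %), LiEt3BH, THF, 0 °C → rt
Reagents that add atoms: none
Why: In this palladium-catalysed hydrogenolysis of an allylic sulfone, zerovalent palladium ionises the C–S bond to a π-allyl complex and hydride is delivered to the less substituted terminus C13', which should keep the C14'–C15' alkene in place and E.

Step 8
Reactants: 9 all-E-hexaprenyl tert-butyldiphenylsilyl ether
Product: 10 all-E-hexaprenol
Conditions: n-Bu4NF, THF, rt; aqueous work-up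
Reagents that add atoms: none
Why: Fluoride-induced cleavage of the Si–O bond is driven by the strong Si–F bond and does not touch the six isolated alkenes.

Step 9
Reactants: 10 all-E-hexaprenol
Product: 11 all-E-hexaprenyl bromide
Conditions: PBr3 (0.4 equiv), Et2O, 0 °C; used crude
Reagents that add atoms: phosphorus tribromide, BrP(Br)Br
Why: The same SN2 bromination of a primary allylic alcohol as in step 1 applies to the longer homologue and should keep the 2'E geometry.

Step 10
Reactants: 11 all-E-hexaprenyl bromide; 12 trimethylsilylacetylene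
Product: 14 (4E,8E,12E,16E,20E)-5,9,13,17,21,25-hexamethyl-1-(trimethylsilyl)hexacosa-4,8,12,16,20,24-hexaen-1-yne, via alkynylmagnesium bromide 13 (not isolated)
Conditions: 12, EtMgBr, THF, 0 °C → rt; CuBr·SMe2 (10 mol %), then 11, 0 °C → rt
Reagents that add atoms: none
Why: In the copper-catalysed allylic alkynylation of an alkynyl Grignard reagent, attack at the γ-carbon would have to build a quaternary centre, so substitution should take place at the primary α-carbon and give the skipped enyne with the E alkene retained.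

Step 11
Reactants: 14 (4E,8E,12E,16E,20E)-5,9,13,17,21,25-hexamethyl-1-(trimethylsilyl)hexacosa-4,8,12,16,20,24-hexaen-1-yne
Product: 15 (4E,8E,12E,16E,20E)-5,9,13,17,21,25-hexamethylhexacosa-4,8,12,16,20,24-hexaen-1-yne
Conditions: K2CO3 (cat.), MeOH/THF, rt
Reagents that add atoms: none
Why: Methanolysis of the C(sp)–Si bond needs only catalytic carbonate, a base too weak to move the skipped enyne into conjugation at room temperature.

Step 12
Reactants: 15 (4E,8E,12E,16E,20E)-5,9,13,17,21,25-hexamethylhexacosa-4,8,12,16,20,24-hexaen-1-yne; 16 dimethyl squarate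
Product: 18 (±)-4-hydroxy-2,3-dimethoxy-4-(all-E-hexaprenylethynyl)cyclobut-2-en-1-one, via lithium acetylide 17 (not isolated)
Conditions: 15, n-BuLi (1.0 equiv), THF, −78 °C; added to 16 (1.2 equiv), THF, −78 °C; sat. aq. NH4Cl at −78 °C
Reagents that add atoms: none
Why: The 1,2-addition of a lithium acetylide to one of the two equivalent squarate carbonyls stops after the first addition at −78 °C under inverse addition, and the new carbinol centre is racemic and later becomes the C4 carbonyl.

Step 13
Reactants: 18 (±)-4-hydroxy-2,3-dimethoxy-4-(all-E-hexaprenylethynyl)cyclobut-2-en-1-one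
Product: 19 (±)-2,3-dimethoxy-4-(triethylsilyloxy)-4-(all-E-hexaprenylethynyl)cyclobut-2-en-1-one
Conditions: Et3SiCl, imidazole, DMAP (cat.), CH2Cl2, 0 °C → rt
Reagents that add atoms: chlorotriethylsilane, CC[Si](Cl)(CC)CC
Why: Silylation of the little-hindered tertiary propargylic alcohol masks the one hydroxyl that must not ionise, so that in step 14 only the newly made secondary hydroxyl can leave.

Step 14
Reactants: 19 (±)-2,3-dimethoxy-4-(triethylsilyloxy)-4-(all-E-hexaprenylethynyl)cyclobut-2-en-1-one
Product: 21 (±)-2-methoxy-4-(triethylsilyloxy)-4-(all-E-hexaprenylethynyl)cyclobut-2-en-1-one, via cyclobutenol 20 (not isolated)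
Conditions: i-Bu2AlH (1.1 equiv), CH2Cl2, −78 °C; then 1 M aq. HCl, CH2Cl2, 0 °C, short contact
Reagents that add atoms: water, O
Why: This is a Stork–Danheiser transposition of a vinylogous ester, in which 1,2-hydride addition gives 20 (a carbinol centre of no consequence), acid expels the secondary hydroxyl with the push of the vinylogous methoxy group, and water adds to the oxocarbenium carbon and methanol leaves, so the new carbonyl sits next to the methoxy-bearing carbon and the new ring CH next to the silyloxy carbon.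

Step 15
Reactants: 21 (±)-2-methoxy-4-(triethylsilyloxy)-4-(all-E-hexaprenylethynyl)cyclobut-2-en-1-one
Product: 22 (±)-4-hydroxy-2-methoxy-4-(all-E-hexaprenylethynyl)cyclobut-2-en-1-one
Conditions: n-Bu4NF/AcOH (1:1), THF, 0 °C
Reagents that add atoms: none
Why: Fluoride desilylation buffered with acetic acid frees the hydroxyl without building up the alkoxide, so that base-induced ring opening and enyne isomerisation are held back, and the free O–H is needed because a silyl ether would pass silicon instead of hydrogen to C5 in step 16.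

Step 16
Reactants: 22 (±)-4-hydroxy-2-methoxy-4-(all-E-hexaprenylethynyl)cyclobut-2-en-1-one
Product: 25 2-methoxy-6-(all-E-hexaprenyl)-1,4-benzoquinone, via alkynyl(vinyl)ketene 23 (not isolated), via ring diradical 24 (not isolated)
Conditions: degassed toluene (0.01 M), 110 °C, Ar, dark; SiO2 chromatography with exclusion of light and base
Reagents that add atoms: none
Why: Heating drives a conrotatory 4π electrocyclic opening of the carbonyl–carbinol bond of 22, and the donor hydroxyl turns outward (torquoselectivity), so ketene 23 forms with its alkyne on the side of the ketene carbon. That carbon (quinone C1) then bonds to the distal alkyne carbon (quinone C6) in a 6-endo-dig closure to diradical 24, an aryl σ-radical at C5 paired with a phenoxyl oxygen on C1, and net transfer of the C4 hydroxyl hydrogen to C5 releases 25 at the quinone oxidation level without any oxidant. This is the Moore rearrangement of 4-alkynyl-4-hydroxycyclobutenones, a known route to 1,4-benzoquinones. No stereocentre is formed, the one of 22 becomes the C4 carbonyl, and the chain alkenes are spectators in hot neutral toluene. The selectivity needed is six- over five-membered closure: the 5-exo-dig mode would place a vinyl radical on the distal carbon, which the saturated C1' methylene cannot stabilise, so the aromatic six-membered diradical should be preferred. The 2,6 pattern is fixed beforehand by the constitution of 22, in which the carbinol carbon adjoins the ring CH and the ketene carbon adjoins the methoxy-bearing carbon.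

## Compound list

1 | (2E,6E)-farnesol | OC/C=C(\C)CC/C=C(\C)CCC=C(C)C | starting material
2 | (2E,6E)-farnesyl bromide | BrC/C=C(\C)CC/C=C(\C)CCC=C(C)C | intermediate
3 | (2E,6E)-farnesyl p-tolyl sulfone | Cc1ccc(cc1)S(=O)(=O)C/C=C(\C)CC/C=C(\C)CCC=C(C)C | intermediate
4 | (2E,6E)-farnesyl tert-butyldiphenylsilyl ether | CC(C)(C)[Si](OC/C=C(\C)CC/C=C(\C)CCC=C(C)C)(c1ccccc1)c1ccccc1 | intermediate
5 | (2E,6E,10E)-12-(tert-butyldiphenylsilyloxy)-2,6,10-trimethyldodeca-2,6,10-trien-1-ol | CC(C)(C)[Si](OC/C=C(\C)CC/C=C(\C)CC/C=C(\C)CO)(c1ccccc1)c1ccccc1 | intermediate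
6 | (2E,6E,10E)-12-bromo-3,7,11-trimethyldodeca-2,6,10-trienyl tert-butyldiphenylsilyl ether | CC(C)(C)[Si](OC/C=C(\C)CC/C=C(\C)CC/C=C(\C)CBr)(c1ccccc1)c1ccccc1 | intermediate
7 | α-lithiated farnesyl p-tolyl sulfone | Cc1ccc(cc1)S(=O)(=O)C([Li])/C=C(\C)CC/C=C(\C)CCC=C(C)C | intermediate
8 | (±)-13-(p-tolylsulfonyl)-all-E-hexaprenyl tert-butyldiphenylsilyl ether | CC(C)(C)[Si](OC/C=C(\C)CC/C=C(\C)CC/C=C(\C)CC(/C=C(\C)CC/C=C(\C)CCC=C(C)C)S(=O)(=O)c1ccc(C)cc1)(c1ccccc1)c1ccccc1 | intermediate
9 | all-E-hexaprenyl tert-butyldiphenylsilyl ether | CC(C)(C)[Si](OC/C=C(\C)CC/C=C(\C)CC/C=C(\C)CC/C=C(\C)CC/C=C(\C)CCC=C(C)C)(c1ccccc1)c1ccccc1 | intermediate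
10 | all-E-hexaprenol, (2E,6E,10E,14E,18E)-3,7,11,15,19,23-hexamethyltetracosa-2,6,10,14,18,22-hexaen-1-ol | OC/C=C(\C)CC/C=C(\C)CC/C=C(\C)CC/C=C(\C)CC/C=C(\C)CCC=C(C)C | intermediate
11 | all-E-hexaprenyl bromide | BrC/C=C(\C)CC/C=C(\C)CC/C=C(\C)CC/C=C(\C)CC/C=C(\C)CCC=C(C)C | intermediate
12 | trimethylsilylacetylene | C#C[Si](C)(C)C | starting material
13 | (trimethylsilylethynyl)magnesium bromide | C[Si](C)(C)C#C[Mg]Br | intermediate
14 | (4E,8E,12E,16E,20E)-5,9,13,17,21,25-hexamethyl-1-(trimethylsilyl)hexacosa-4,8,12,16,20,24-hexaen-1-yne | C[Si](C)(C)C#CC/C=C(\C)CC/C=C(\C)CC/C=C(\C)CC/C=C(\C)CC/C=C(\C)CCC=C(C)C | intermediate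
15 | (4E,8E,12E,16E,20E)-5,9,13,17,21,25-hexamethylhexacosa-4,8,12,16,20,24-hexaen-1-yne | C#CC/C=C(\C)CC/C=C(\C)CC/C=C(\C)CC/C=C(\C)CC/C=C(\C)CCC=C(C)C | intermediate
16 | dimethyl squarate | COC1=C(OC)C(=O)C1=O | starting material
17 | lithium acetylide of 15 | [Li]C#CC/C=C(\C)CC/C=C(\C)CC/C=C(\C)CC/C=C(\C)CC/C=C(\C)CCC=C(C)C | intermediate
18 | (±)-4-hydroxy-2,3-dimethoxy-4-(all-E-hexaprenylethynyl)cyclobut-2-en-1-one | COC1=C(OC)C(O)(C#CC/C=C(\C)CC/C=C(\C)CC/C=C(\C)CC/C=C(\C)CC/C=C(\C)CCC=C(C)C)C1=O | intermediate
19 | (±)-2,3-dimethoxy-4-(triethylsilyloxy)-4-(all-E-hexaprenylethynyl)cyclobut-2-en-1-one | COC1=C(OC)C(O[Si](CC)(CC)CC)(C#CC/C=C(\C)CC/C=C(\C)CC/C=C(\C)CC/C=C(\C)CC/C=C(\C)CCC=C(C)C)C1=O | intermediate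
20 | 2,3-dimethoxy-4-(triethylsilyloxy)-4-(all-E-hexaprenylethynyl)cyclobut-2-en-1-ol (diastereomer mixture) | COC1=C(OC)C(O[Si](CC)(CC)CC)(C#CC/C=C(\C)CC/C=C(\C)CC/C=C(\C)CC/C=C(\C)CC/C=C(\C)CCC=C(C)C)C1O | intermediate
21 | (±)-2-methoxy-4-(triethylsilyloxy)-4-(all-E-hexaprenylethynyl)cyclobut-2-en-1-one | COC1=CC(O[Si](CC)(CC)CC)(C#CC/C=C(\C)CC/C=C(\C)CC/C=C(\C)CC/C=C(\C)CC/C=C(\C)CCC=C(C)C)C1=O | intermediate
22 | (±)-4-hydroxy-2-methoxy-4-(all-E-hexaprenylethynyl)cyclobut-2-en-1-one | COC1=CC(O)(C#CC/C=C(\C)CC/C=C(\C)CC/C=C(\C)CC/C=C(\C)CC/C=C(\C)CCC=C(C)C)C1=O | intermediate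
23 | alkynyl(vinyl)ketene, hydroxyl trans and alkyne cis to the ketene arm | COC(=C=O)/C=C(/O)C#CC/C=C(\C)CC/C=C(\C)CC/C=C(\C)CC/C=C(\C)CC/C=C(\C)CCC=C(C)C | intermediate
24 | 4-hydroxy-2-methoxy-6-(all-E-hexaprenyl)phenoxyl-5-yl diradical | COc1cc(O)[c]c(C/C=C(\C)CC/C=C(\C)CC/C=C(\C)CC/C=C(\C)CC/C=C(\C)CCC=C(C)C)c1[O] | intermediate
25 | 2-methoxy-6-(all-E-hexaprenyl)-1,4-benzoquinone | COC1=CC(=O)C=C(C/C=C(\C)CC/C=C(\C)CC/C=C(\C)CC/C=C(\C)CC/C=C(\C)CCC=C(C)C)C1=O | target

## Step count and risks

Total step count: 16.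
Longest linear sequence: 14 steps (steps 3–16, from farnesol 1).

**First risk, step 16.**
- The ketene may leak into five-membered closure.
- The radical centres of 24 may abstract hydrogen from the doubly activated C1' methylene.
- The hot product may tautomerise to a quinone methide and close to a chromenol.
- The fallback gives up the ring expansion, forms the C6–C1' bond by aryl–allyl coupling, sets out from 11 and comes back at 25.
- Commercial 5-bromovanillin is taken by Dakin oxidation (H2O2, aq. NaOH) to 2-bromo-6-methoxybenzene-1,4-diol F1.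
- Methylation (Me2SO4, K2CO3, acetone) gives 1-bromo-2,3,5-trimethoxybenzene F2.
- Bromine–lithium exchange (n-BuLi, THF, −78 °C), transmetalation with CuBr·SMe2 and allylation with 11 should give 1-(all-E-hexaprenyl)-2,3,5-trimethoxybenzene F3.
- Oxidative demethylation of the para-dimethoxy pair with (NH4)2Ce(NO3)6 in MeCN/H2O at 0 °C then leads to 25.

**Second risk, step 14.**
- Under Brønsted acid the tertiary propargylic silyloxy group may ionise in place of the secondary hydroxyl.
- The silyl group may be lost before the transposition.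
- The polyene may begin to cyclise on long acid contact.
- The fallback replaces protonation by chemoselective acylation of the only free hydroxyl, sets out from 19 and comes back at 21.
- The i-Bu2AlH reduction is worked up with aqueous potassium sodium tartrate so that 20 is isolated.
- Trifluoroacetic anhydride and pyridine in CH2Cl2 at −78 °C convert 20 into the 1-trifluoroacetate of 20 F4.
- F4 should ionise on its own at low temperature, and a quench with aqueous NaHCO3 delivers 21 without free acid.

**Third risk, step 4.**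
- Site selectivity among the three trisubstituted alkenes may be poor.
- The alcohol may be over-oxidised to the enal.
- The fallback rebuilds the chain terminus instead of oxidising a C–H bond, sets out from 4 and comes back at 5.
- NBS in aqueous THF should attack the terminal alkene to give the 10-bromo-11-hydroxy derivative of 4 F5.
- K2CO3 in MeOH closes F5 to the 10,11-epoxide of 4 F6.
- H5IO6 in THF/Et2O cleaves F6 to (4E,8E)-10-(tert-butyldiphenylsilyloxy)-4,8-dimethyldeca-4,8-dienal F7.
- An E-selective Wittig reaction with the stabilised ylide Ph3P=C(CH3)CO2Et gives ethyl (2E,6E,10E)-12-(tert-butyldiphenylsilyloxy)-2,6,10-trimethyldodeca-2,6,10-trienoate F8.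
- i-Bu2AlH (CH2Cl2, −78 °C) reduces F8 to 5.

## Further compounds

F1 | step 16 | 2-bromo-6-methoxybenzene-1,4-diol | COc1cc(O)cc(Br)c1O
F2 | step 16 | 1-bromo-2,3,5-trimethoxybenzene | COc1cc(Br)c(OC)c(OC)c1
F3 | step 16 | 1-(all-E-hexaprenyl)-2,3,5-trimethoxybenzene | COc1cc(C/C=C(\C)CC/C=C(\C)CC/C=C(\C)CC/C=C(\C)CC/C=C(\C)CCC=C(C)C)c(OC)c(OC)c1
F4 | step 14 | 1-trifluoroacetate of 20 | COC1=C(OC)C(O[Si](CC)(CC)CC)(C#CC/C=C(\C)CC/C=C(\C)CC/C=C(\C)CC/C=C(\C)CC/C=C(\C)CCC=C(C)C)C1OC(=O)C(F)(F)F
F5 | step 4 | 10-bromo-11-hydroxy derivative of 4 (racemic) | CC(C)(C)[Si](OC/C=C(\C)CC/C=C(\C)CCC(Br)C(C)(C)O)(c1ccccc1)c1ccccc1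
F6 | step 4 | 10,11-epoxide of 4 (racemic) | CC(C)(C)[Si](OC/C=C(\C)CC/C=C(\C)CCC1OC1(C)C)(c1ccccc1)c1ccccc1
F7 | step 4 | (4E,8E)-10-(tert-butyldiphenylsilyloxy)-4,8-dimethyldeca-4,8-dienal | CC(C)(C)[Si](OC/C=C(\C)CC/C=C(\C)CCC=O)(c1ccccc1)c1ccccc1
F8 | step 4 | ethyl (2E,6E,10E)-12-(tert-butyldiphenylsilyloxy)-2,6,10-trimethyldodeca-2,6,10-trienoate | CC(C)(C)[Si](OC/C=C(\C)CC/C=C(\C)CC/C=C(\C)C(=O)OCC)(c1ccccc1)c1ccccc1
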